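## Analysis of the target

The target 11 is a monocyclic 4H-pyran-4-one in which every ring carbon is substituted. With the ring numbered O1, C2, C3, C4 (carbonyl), C5, C6, a propanoyl group sits on C2 and bromine on C3, C5 and C6. There is no stereocentre, so the problem is one of regiochemistry and functional-group tolerance. The bromines are of two kinds. C3 and C5 are the α-carbons of the vinylogous ester and are where a pyranone reacts with electrophiles. C6, next to the ring oxygen, is a β-carbon and is electrophilic, so its bromine cannot be introduced by electrophilic substitution of C–H. The C6–Br bond is also a vinylogous acyl bromide and the most fragile group, because alkoxides, amines and water under forcing acid displace it by addition–elimination. The ethyl ketone is the second sensitive site, since its methylene is brominated through the enol or an enol ether. The plan rests on reading O1–C2–C3–C4 as the oxa-diene of an acylketene (acyl oxygen, acyl carbon, α-carbon, ketene carbon) and C5–C6 as an alkyne-level two-carbon unit that already carries the C6 bromine.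

## Retrosynthetic reasoning

**11 to 10.** No skeletal bond is cut first; the side-chain carbonyl of 11 is traced back to the dimethyl ketal 10. A free ethyl ketone would be brominated at its methylene in the halogenation, and further back it would place a second carbonyl next to the acylketene. The forward step must free the ketone by acid hydrolysis without water displacing the C6 bromide.

**10 to 9.** The C3–Br and C5–Br bonds are cut and C6–Br is kept. C3 and C5 are the nucleophilic ring carbons, so both bromines can come from one electrophilic bromination: C3 from C–H, and C5 from a C–Si bond by ipso substitution. The silyl group of 9 costs nothing extra because the preceding step needs it. An unbuffered bromination would release acid and a silyl halide, which ionise the ketal to an enol ether and lead to side-chain bromination. A hindered base is therefore part of the forward step.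

**9 to 8 and 7.** The ring is opened at C4–C5 and O1–C6. This is the only pair of cuts that removes C5–C6 as one stable two-carbon piece carrying the C6 bromine, and it leaves O1–C2–C3–C4 as acylketene 8. Cuts through O1–C2 or C3–C4 would instead require a polyhalogenated dicarbonyl chain. The gain is convergence: the ring and the most awkward bromine come from two small fragments in one step. The forward reaction must join the ketene carbon to the silylated carbon of 7 and the acyl oxygen to the brominated carbon; the silyl group is there to enforce this orientation.

**8 to 5.** Acylketene 8 cannot be stored. It is traced to acyl Meldrum's acid 5, which releases it on heating by a fragmentation that gives only volatile by-products.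

**5 to 3 and 4.** The bond between the acyl carbon (future C2) and C5 of Meldrum's acid 4 (future C3) is cut. The forward reaction is a carbodiimide-mediated C-acylation, which tolerates the ketal.

**3 to 2 to 1.** Acid 3 comes from ester 2 by saponification, and 2 from the commercial α-keto ester 1 by ketalisation. The ketal is installed at the ester stage, where the activated ketone reacts readily.

**7 to 6.** The C–Br bond is cut; the terminal alkyne 6 is brominated at carbon with the silyl group left in place.

## Alternatives that were turned down

**Alternative 1:** The ring is opened at O1–C2 to the acyclic (Z)-ethoxy enynone A1, whose ether oxygen becomes O1. In the forward key step two equivalents of bromine act on A1. A bromonium ion forms on the alkyne, the enol ether oxygen attacks the far alkyne carbon in a 6-endo closure, bromide removes the ethyl group, and the second equivalent brominates C5, giving A2.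
- For: halocyclisation of ynones by ether oxygen with dealkylation is an established ring synthesis, so precedent is stronger than for the chosen key step. The ring and two bromines arrive in one operation.
- Against: the enol ether double bond of A1 is far more nucleophilic than the ynone triple bond, so bromine should attack it first. Only the Z isomer can close. A2 also still has hydrogen at C6, the one position that electrophilic bromination cannot reach.
- Comparison: a metalation–bromination next to two ring bromines, desilylation and oxidation must follow, which is three steps after ring closure against two in the chosen route. The chosen route is weaker on precedent but delivers the C6 bromine with the ring and keeps the side chain at the ketone oxidation level.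

**Alternative 2:** Only O1–C6 is cut, giving the open-chain tetrabromide A3 with every bromine already in the chain. With K2CO3 the enol oxygen of the carbonyl at future C2 adds to the CBr2 terminus and bromide leaves, closing the ring to A4, which is the same compound as 10.
- For: the ring closure has no regiochemical question, addition–elimination on a β,β-dihalo enone is dependable, and A4 is one hydrolysis from the target. After ring closure this route is one step shorter than the chosen one and needs no separate bromination.
- Against: the burden moves to A3, which combines a tribromoacryloyl unit, an α-bromo-1,3-diketone and a ketal. Its assembly needs acylation with a tribromoacryloyl electrophile that is itself a Michael acceptor, then selective monobromination of the central carbon. The chain is prone to retro-Claisen cleavage under the carbonate used for closure.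
- Comparison: this alternative is stronger at the end. The chosen route offers stable fragments made in two or three routine steps each and confines the uncertainty to a single step.

**Alternative 3:** C2–C3 and C3–C4 are cut, removing C3 and its bromine as a carbene carbon and leaving the furan A5 (drawn with a tert-butyldimethylsilyl ether on the ring oxygen). Dibromocarbene from bromoform and KOC(CH3)3 adds to the siloxy-bearing double bond, and the siloxycyclopropane opens with loss of bromide and silyl to give A6.
- For: dihalocarbene ring expansion of silyl enol ethers to α-halo enones is well precedented, and the carbonyl and C3–Br appear together. A6 carries all three bromines.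
- Against: A5 is an electron-rich, acid-labile 3-siloxyfuran with two bromines and a protected carbinol, and building it regioselectively is a multi-step problem. The tert-butoxide base can displace the C6 bromide of A6.
- Comparison: desilylation and oxidation still follow, the same number of steps as after the chosen key step, but at the end of a longer linear sequence. The key-step type is better supported than the chosen one; the chosen route offers convergence and non-basic conditions after ring formation.

Key step: step 5

Remark: 5 is drawn as its hydrogen-bonded enol, the tautomer in which acyl Meldrum's acids exist; racemic compounds are written without stereodescriptors.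

## Steps

Step 1
Reactants: 1 methyl 2-oxobutanoate
Product: 2 methyl 2,2-dimethoxybutanoate
Conditions: HC(OMe)3, MeOH, cat. p-TsOH·H2O, 60 °C; then NaHCO3
Reagents that add atoms: trimethyl orthoformate COC(OC)OC; methanol CO
Why: Acid-catalysed ketalisation of an activated α-keto ester, with the orthoformate removing water so that the equilibrium lies on the ketal side. Neutralisation before concentration prevents loss of methanol to the enol ether.

Step 2
Reactants: 2 methyl 2,2-dimethoxybutanoate
Product: 3 2,2-dimethoxybutanoic acid
Conditions: LiOH·H2O, THF/H2O, 0 °C to rt; then cold 1 M HCl to pH 3
Reagents that add atoms: lithium hydroxide [Li+].[OH-]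
Why: Ester saponification; the ketal is inert to base, and the adjacent carboxyl group slows its acid hydrolysis enough to allow a brief cold acidification.

Step 3
Reactants: 3 2,2-dimethoxybutanoic acid; 4 Meldrum's acid (2,2-dimethyl-1,3-dioxane-4,6-dione)
Product: 5 5-(1-hydroxy-2,2-dimethoxybutylidene)-2,2-dimethyl-1,3-dioxane-4,6-dione
Conditions: DCC, DMAP, CH2Cl2, 0 °C to rt; cold aq. citric acid wash
Reagents that add atoms: none
Why: Carbodiimide-mediated C-acylation of Meldrum's acid with DMAP as acyl-transfer catalyst. The product should be obtained as the enol and used without chromatography.

Step 4
Reactants: 6 ethynyltrimethylsilane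
Product: 7 (bromoethynyl)trimethylsilane
Conditions: NBS (1.05 equiv), AgNO3 (10 mol %), acetone, rt, dark
Reagents that add atoms: N-bromosuccinimide O=C1CCC(=O)N1Br
Why: Silver-catalysed bromination of a terminal alkyne through the silver acetylide. Keeping the brominating agent near one equivalent avoids further bromination at the C–Si bond.

Step 5
Reactants: 5 5-(1-hydroxy-2,2-dimethoxybutylidene)-2,2-dimethyl-1,3-dioxane-4,6-dione; 7 (bromoethynyl)trimethylsilane
Product: 9 6-bromo-2-(1,1-dimethoxypropyl)-5-(trimethylsilyl)-4H-pyran-4-one, via 4,4-dimethoxyhex-1-ene-1,3-dione 8 (not isolated)
Conditions: PhMe, 110 °C, slow addition of 5 to 7 (5 equiv), N2 sweep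
Reagents that add atoms: none
Why: Proposed new method: heating 5 causes a retro-[4+2] fragmentation that expels acetone and CO2 and leaves acylketene 8, whose s-cis O1=C2–C3=C4 unit is an electron-poor oxa-diene with its electrophilic site at the ketene carbon C4. The silicon-bearing carbon of 7 should attack C4, because the vinyl cation developing on the other alkyne carbon is β to silicon and carries a bromine lone pair; collapse of the acyl enolate oxygen onto that carbon then forms O1–C6, so the six-membered ring closes by a polar, asynchronous or stepwise [4+2] annulation (C4–C5 first, then O1–C6, a 6-endo closure if the intermediate is an open zwitterion). The closest known reactions are the [4+2] cycloadditions of thermally generated acylketenes with ynol ethers and ynamines to 4-pyranones and the Friedel–Crafts acylation of alkynylsilanes at the silylated carbon; what is new is a halo(silyl)alkyne, a much weaker nucleophile, as the two-carbon partner. No stereocentre is formed. The step needs regioselectivity (C4 to the silylated carbon, O1 to the brominated carbon), which the β-silicon effect and bromine lone-pair donation should secure together. It also needs the acylketene to choose the alkyne over itself, which is addressed by adding 5 slowly to a large excess of 7 while the released acetone is swept out. The ketal keeps the side-chain carbon from being a second carbonyl, so 8 has only one oxa-diene.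

Step 6
Reactants: 9 6-bromo-2-(1,1-dimethoxypropyl)-5-(trimethylsilyl)-4H-pyran-4-one
Product: 10 2,3,5-tribromo-6-(1,1-dimethoxypropyl)-4H-pyran-4-one
Conditions: Br2 (2.2 equiv), 2,6-lutidine (2.5 equiv), CH2Cl2, 0 °C to rt
Reagents that add atoms: bromine BrBr
Why: Electrophilic bromination at the two nucleophilic ring carbons: C3–H by addition–elimination through the O1-stabilised C2 cation, and C5 by ipso bromodesilylation through a C6 cation that is β to silicon and next to O1. The hindered base takes up HBr so that the ketal is not ionised to an enol ether, and it is too bulky to displace the C6 bromide.

Step 7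
Reactants: 10 2,3,5-tribromo-6-(1,1-dimethoxypropyl)-4H-pyran-4-one
Product: 11 2,3,5-tribromo-6-propanoyl-4H-pyran-4-one
Conditions: TFA/H2O (10:1), CH2Cl2, 0 °C to rt
Reagents that add atoms: water O
Why: Acid-catalysed ketal hydrolysis. Strong acid with little water is chosen because the oxocarbenium ion next to the tribrominated ring forms reluctantly, and the low temperature should limit attack of water at C6.

## Compound list

1 | methyl 2-oxobutanoate | CCC(=O)C(=O)OC | starting material
2 | methyl 2,2-dimethoxybutanoate | CCC(OC)(OC)C(=O)OC | intermediate
3 | 2,2-dimethoxybutanoic acid | CCC(OC)(OC)C(=O)O | intermediate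
4 | Meldrum's acid (2,2-dimethyl-1,3-dioxane-4,6-dione) | CC1(C)OC(=O)CC(=O)O1 | starting material
5 | 5-(1-hydroxy-2,2-dimethoxybutylidene)-2,2-dimethyl-1,3-dioxane-4,6-dione | CCC(OC)(OC)C(O)=C1C(=O)OC(C)(C)OC1=O | intermediate
6 | ethynyltrimethylsilane | C[Si](C)(C)C#C | starting material
7 | (bromoethynyl)trimethylsilane | C[Si](C)(C)C#CBr | intermediate
8 | 4,4-dimethoxyhex-1-ene-1,3-dione (acylketene, not isolated) | CCC(OC)(OC)C(=O)C=C=O | intermediate
9 | 6-bromo-2-(1,1-dimethoxypropyl)-5-(trimethylsilyl)-4H-pyran-4-one | CCC(OC)(OC)c1cc(=O)c([Si](C)(C)C)c(Br)o1 | intermediate
10 | 2,3,5-tribromo-6-(1,1-dimethoxypropyl)-4H-pyran-4-one | CCC(OC)(OC)c1oc(Br)c(Br)c(=O)c1Br | intermediate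
11 | 2,3,5-tribromo-6-propanoyl-4H-pyran-4-one | CCC(=O)c1oc(Br)c(Br)c(=O)c1Br | target

## Step count and least certain steps

Total step count: 7. Longest linear sequence: 6 (steps 1, 2, 3, 5, 6, 7); step 4 is a one-step branch.

**Step 5 (key step).** The bromoalkyne is a weak nucleophile. The acylketene may therefore be consumed by self-condensation, or recombine with the acetone it has just lost, before the alkyne adds. A [2+2] addition across the ketene C=C is a further diversion. Loss of silicon from an open zwitterion would not matter, because the C5–H so formed is brominated in step 6 as well.

The fallback uses known reaction types, sets out from 5 and returns at 10.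
- Thermolysis of 5 in toluene with butyl vinyl ether, an established acylketene trap, should give racemic 2-butoxy-6-(1,1-dimethoxypropyl)-2,3-dihydro-4H-pyran-4-one F1.
- Loss of butanol with catalytic p-TsOH in dry toluene should give 2-(1,1-dimethoxypropyl)-4H-pyran-4-one F2.
- Br2 and 2,6-lutidine should brominate C3 and C5 to 3,5-dibromo-2-(1,1-dimethoxypropyl)-4H-pyran-4-one F3.
- The one remaining ring C–H, at C6 next to the ring oxygen, is metalated with TMPMgCl·LiCl in THF at low temperature, a known mode of metalating 4-pyranones and chromones. Quenching with 1,2-dibromo-1,1,2,2-tetrachloroethane should give 10.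

This keeps the acylketene as the four-atom piece but no longer brings the C6 bromine in with the alkyne.

**Step 6.** The bromotrimethylsilane and HBr formed may ionise the ketal, with loss of methanol to a methyl enol ether and bromination of the side-chain methylene. Attack of the base at C6 is a lesser risk.

The fallback carries the side chain at the alcohol oxidation level, where nothing can ionise or enolise. It sets out from 4 and 7 and returns at 11.
- Racemic methyl 2-hydroxybutanoate F4 is silylated (TBSCl, imidazole) to methyl 2-[(tert-butyldimethylsilyl)oxy]butanoate F5 and saponified with LiOH to 2-[(tert-butyldimethylsilyl)oxy]butanoic acid F6.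
- F6 is condensed with 4 as in step 3 to 5-{2-[(tert-butyldimethylsilyl)oxy]-1-hydroxybutylidene}-2,2-dimethyl-1,3-dioxane-4,6-dione F7.
- F7 and 7 under the conditions of step 5 should give racemic 6-bromo-2-{1-[(tert-butyldimethylsilyl)oxy]propyl}-5-(trimethylsilyl)-4H-pyran-4-one F8.
- Bromination as in step 6 should give racemic 2,3,5-tribromo-6-{1-[(tert-butyldimethylsilyl)oxy]propyl}-4H-pyran-4-one F9, the same compound as A6.
- Aqueous HF in MeCN frees racemic 2,3,5-tribromo-6-(1-hydroxypropyl)-4H-pyran-4-one F10, and Dess–Martin periodinane oxidises it to 11.

**Step 7.** The ketal is deactivated by the tribrominated ring and needs strong acid to ionise. Under that acid, water may add to C6 of the protonated pyranone and the C6 bromide is lost by hydrolysis.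

The fallback reverses the order of the last two steps. It sets out from 9 and returns at 11.
- The ketal of 9 is hydrolysed first with dilute aqueous HCl in THF. At this stage the ring is less electron-poor, so the ketal ionises more easily and C6 is less electrophilic. This should give 6-bromo-2-propanoyl-5-(trimethylsilyl)-4H-pyran-4-one F11.
- F11 is brominated with Br2 and 2,6-lutidine as in step 6 to give 11 directly.

The price is that the ethyl ketone is exposed to bromine, so the buffer must keep enolisation slower than ring substitution. Loss of the silyl group by protonation at C5 during the hydrolysis would do no harm, since that position is brominated either way.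

**Step 3.** The O-acylisourea of this hindered α,α-disubstituted acid may rearrange to an unreactive N-acylurea, and part of the ketal may be lost in the acidic wash that removes DMAP.

The fallback replaces the acylketene precursor. It sets out from 2 and returns at 9.
- Claisen condensation of 2 with the lithium enolate of tert-butyl acetate (LDA, THF, −78 °C) should give tert-butyl 4,4-dimethoxy-3-oxohexanoate F12.
- On heating in xylene at about 140 °C, this β-keto tert-butyl ester loses tert-butanol to give the same acylketene 8, which in the presence of 7 should lead to 9.

## Further compounds

F1 | step 5 | 2-butoxy-6-(1,1-dimethoxypropyl)-2,3-dihydro-4H-pyran-4-one (racemic) | CCCCOC1CC(=O)C=C(O1)C(OC)(OC)CC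
F2 | step 5 | 2-(1,1-dimethoxypropyl)-4H-pyran-4-one | CCC(OC)(OC)c1cc(=O)cco1
F3 | step 5 | 3,5-dibromo-2-(1,1-dimethoxypropyl)-4H-pyran-4-one | CCC(OC)(OC)c1occ(Br)c(=O)c1Br
F4 | step 6 | methyl 2-hydroxybutanoate (racemic) | CCC(O)C(=O)OC
F5 | step 6 | methyl 2-[(tert-butyldimethylsilyl)oxy]butanoate (racemic) | CCC(O[Si](C)(C)C(C)(C)C)C(=O)OC
F6 | step 6 | 2-[(tert-butyldimethylsilyl)oxy]butanoic acid (racemic) | CCC(O[Si](C)(C)C(C)(C)C)C(=O)O
F7 | step 6 | 5-{2-[(tert-butyldimethylsilyl)oxy]-1-hydroxybutylidene}-2,2-dimethyl-1,3-dioxane-4,6-dione (racemic) | CCC(O[Si](C)(C)C(C)(C)C)C(O)=C1C(=O)OC(C)(C)OC1=O
F8 | step 6 | 6-bromo-2-{1-[(tert-butyldimethylsilyl)oxy]propyl}-5-(trimethylsilyl)-4H-pyran-4-one (racemic) | CCC(O[Si](C)(C)C(C)(C)C)c1cc(=O)c([Si](C)(C)C)c(Br)o1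
F9 | step 6 | 2,3,5-tribromo-6-{1-[(tert-butyldimethylsilyl)oxy]propyl}-4H-pyran-4-one (racemic) | CCC(O[Si](C)(C)C(C)(C)C)c1oc(Br)c(Br)c(=O)c1Br
F10 | step 6 | 2,3,5-tribromo-6-(1-hydroxypropyl)-4H-pyran-4-one (racemic) | CCC(O)c1oc(Br)c(Br)c(=O)c1Br
F11 | step 7 | 6-bromo-2-propanoyl-5-(trimethylsilyl)-4H-pyran-4-one | CCC(=O)c1cc(=O)c([Si](C)(C)C)c(Br)o1
F12 | step 3 | tert-butyl 4,4-dimethoxy-3-oxohexanoate | CCC(OC)(OC)C(=O)CC(=O)OC(C)(C)C
A1 | alternative 1 | (1Z)-6-[(tert-butyldimethylsilyl)oxy]-1-ethoxyoct-1-en-4-yn-3-one (racemic) | CCO/C=C\C(=O)C#CC(CC)O[Si](C)(C)C(C)(C)C
A2 | alternative 1 | 3,5-dibromo-2-{1-[(tert-butyldimethylsilyl)oxy]propyl}-4H-pyran-4-one (racemic) | CCC(O[Si](C)(C)C(C)(C)C)c1occ(Br)c(=O)c1Br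
A3 | alternative 2 | 1,1,2,4-tetrabromo-6,6-dimethoxyoct-1-ene-3,5-dione (racemic) | CCC(OC)(OC)C(=O)C(Br)C(=O)C(Br)=C(Br)Br
A4 | alternative 2 | 2,3,5-tribromo-6-(1,1-dimethoxypropyl)-4H-pyran-4-one | CCC(OC)(OC)c1oc(Br)c(Br)c(=O)c1Br
A5 | alternative 3 | 2,3-dibromo-4-[(tert-butyldimethylsilyl)oxy]-5-{1-[(tert-butyldimethylsilyl)oxy]propyl}furan (racemic) | CCC(O[Si](C)(C)C(C)(C)C)c1oc(Br)c(Br)c1O[Si](C)(C)C(C)(C)C
A6 | alternative 3 | 2,3,5-tribromo-6-{1-[(tert-butyldimethylsilyl)oxy]propyl}-4H-pyran-4-one (racemic) | CCC(O[Si](C)(C)C(C)(C)C)c1oc(Br)c(Br)c(=O)c1Br
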